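**Retrosynthetic overview**
1. Numbering: C1 is the ketone carbon, C2–C9 are the eight CH2 groups, and C9 carries the 4-hydroxyphenyl ring. The chain is cut once, at C3–C4, by a reductive decarboxylative Giese addition under visible-light photoredox catalysis.
2. Enabling feature: C3 lies β to the C1 carbonyl on the 2,6-dimethoxyphenyl ring, so C2=C3 of the corresponding aryl vinyl ketone is an electron-poor radical acceptor with a free CH2 terminus. C4 is a plain CH2 that can be carried as the α-carbon of a carboxylic acid and released as a nucleophilic primary radical by loss of CO2.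
3. C1–C3 half: 1-(2,6-dimethoxyphenyl)prop-2-en-1-one, made by α-methylenation of 2',6'-dimethoxyacetophenone.
4. C4–C9 half: the N-hydroxyphthalimide ester of 7-(4-hydroxyphenyl)heptanoic acid, made from 4-iodophenol and hept-6-ynoic acid by Sonogashira coupling, hydrogenation and activation. The phenol is never protected.
5. No ring is formed, because both benzene rings are bought. The key step is the last step and gives the target directly, with the activating group leaving in the same operation.

Key step: step 5

Remark on the chemistry: the target has no stereocentre and no stereogenic double bond. It is achiral, so no step has to control configuration.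

**Step 1**
Reactants: 1 4-iodophenol; 2 hept-6-ynoic acid
Product: 3 7-(4-hydroxyphenyl)hept-6-ynoic acid
Conditions: PdCl2(PPh3)2 (2 mol %), CuI (4 mol %), Et3N (5 equiv), degassed THF, rt to 50 °C; then 1 M HCl work-up
Reagents that add atoms: none
Why: Sonogashira coupling, in which the aryl iodide adds oxidatively to Pd(0) under mild conditions and couples with the copper acetylide of 2, while the phenol and the acid travel as triethylammonium salts and seven-membered enol-lactone formation from the alkynoic acid is too slow to compete.

**Step 2**
Reactants: 3 7-(4-hydroxyphenyl)hept-6-ynoic acid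
Product: 4 7-(4-hydroxyphenyl)heptanoic acid
Conditions: H2 (1 atm), 10% Pd/C, EtOAc–EtOH, rt
Reagents that add atoms: none
Why: Heterogeneous catalytic hydrogenation should saturate the aryl alkyne fully at 1 atm without touching the phenol ring or the acid, and it removes the π bond that would otherwise trap the later radical by 5-exo cyclisation.

**Step 3**
Reactants: 4 7-(4-hydroxyphenyl)heptanoic acid
Product: 5 1,3-dioxoisoindolin-2-yl 7-(4-hydroxyphenyl)heptanoate
Conditions: N-hydroxyphthalimide (1.05 equiv), DIC (1.1 equiv), THF, 0 °C to rt, no DMAP and no added base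
Reagents that add atoms: N-hydroxyphthalimide, O=C1c2ccccc2C(=O)N1O
Why: Carbodiimide active-ester formation, in which the much more acidic, α-effect N–OH nucleophile should intercept the O-acylisourea far faster than the neutral phenol when no acyl-transfer catalyst is present, as in the standard preparation of N-hydroxyimide esters of hydroxyphenylalkanoic acids.

**Step 4**
Reactants: 6 1-(2,6-dimethoxyphenyl)ethan-1-one (2',6'-dimethoxyacetophenone)
Product: 7 1-(2,6-dimethoxyphenyl)prop-2-en-1-one
Conditions: (CH2O)n (2.5 equiv), i-Pr2NH·TFA (1 equiv), TFA (10 mol %), THF, reflux; short silica plug, kept cold and used promptly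
Reagents that add atoms: paraformaldehyde (as formaldehyde), C=O
Why: Mannich-type α-methylenation, in which the enol of the methyl ketone attacks the iminium ion from formaldehyde and diisopropylamine and the bulky amine then leaves by β-elimination; this is a standard way from aryl methyl ketones to aryl vinyl ketones and cannot over-react because the new α-carbon is vinylic.

**Step 5**
Reactants: 5 1,3-dioxoisoindolin-2-yl 7-(4-hydroxyphenyl)heptanoate; 7 1-(2,6-dimethoxyphenyl)prop-2-en-1-one
Product: 8 1-(2,6-dimethoxyphenyl)-9-(4-hydroxyphenyl)nonan-1-one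
Conditions: 5 (1 equiv), 7 (2 equiv), Hantzsch ester (1.5 equiv), Ru(bpy)3(PF6)2 (1 mol %), degassed CH2Cl2 (0.2 M), blue LEDs (450 nm), rt
Reagents that add atoms: none
Why: Mechanism: photoexcited Ru(II) is reductively quenched by the Hantzsch ester, and the resulting Ru(I) transfers one electron into the phthalimide unit of 5, whose N–O bond breaks and whose carboxyl radical loses CO2 to leave the primary 6-(4-hydroxyphenyl)hexyl radical centred on the future C4. This nucleophilic radical adds to the unsubstituted CH2 terminus (future C3) of the electron-poor C2=C3 bond of 7, and the electrophilic α-keto radical at C2 is capped by hydrogen transfer from the Hantzsch ester or its radical cation, which ends as the pyridine while the phthalimide anion takes up the remaining proton. The closest known reaction type is the visible-light reductive decarboxylative Giese addition of N-(acyloxy)phthalimides to enones and acrylates, which is established for primary fatty-acid-derived esters and for vinyl ketones. No ring is closed and no stereocentre is created. The step needs cross-coupling instead of radical dimerisation, attack at C3 instead of C1, and addition faster than hydrogen capture or a 1,6-hydrogen shift from benzylic C9; these are secured by polarity matching between the alkyl radical and the enone, the free β-CH2, the two ortho-methoxy groups that shield C1, and an excess of 7 at high concentration. The same ortho-methoxy groups twist the aryl ring out of conjugation with C1=O, so 7 should be too hard to reduce for Ru(I) and stay out of radical-anion chemistry, and the free phenol should be tolerated because the medium is reducing and base-free, so neither phenoxide acyl transfer, oxa-Michael addition nor lasting phenoxyl formation is expected.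

**Compound list**
1 | 4-iodophenol | Oc1ccc(I)cc1 | starting material
2 | hept-6-ynoic acid | C#CCCCCC(=O)O | starting material
3 | 7-(4-hydroxyphenyl)hept-6-ynoic acid | O=C(O)CCCCC#Cc1ccc(O)cc1 | intermediate
4 | 7-(4-hydroxyphenyl)heptanoic acid | O=C(O)CCCCCCc1ccc(O)cc1 | intermediate
5 | 1,3-dioxoisoindolin-2-yl 7-(4-hydroxyphenyl)heptanoate | O=C(CCCCCCc1ccc(O)cc1)ON1C(=O)c2ccccc2C1=O | intermediate
6 | 1-(2,6-dimethoxyphenyl)ethan-1-one | COc1cccc(OC)c1C(C)=O | starting material
7 | 1-(2,6-dimethoxyphenyl)prop-2-en-1-one | COc1cccc(OC)c1C(=O)C=C | intermediate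
8 | 1-(2,6-dimethoxyphenyl)-9-(4-hydroxyphenyl)nonan-1-one | COc1cccc(OC)c1C(=O)CCCCCCCCc1ccc(O)cc1 | target

**Total step count:** 5
**Longest linear sequence:** 4 steps (steps 1, 2, 3 and 5)

**Steps most likely to fail**

1. Step 5.
   - Risk: telomerisation of the vinyl ketone, premature hydrogen capture by the primary radical, or a hydrogen shift from the benzylic position may outrun the bimolecular addition.
   - Fallback: it sets out from 1 and 7 and comes back at 8. The radical union is replaced by a polar, copper-catalysed conjugate addition to the same C3 terminus.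
   - Compound 1 is benzylated (BnBr, K2CO3, acetone, reflux) to 1-(benzyloxy)-4-iodobenzene F1.
   - 6-Bromohex-1-ene is hydroborated with 9-BBN (THF, 0 °C to rt) to 9-(6-bromohexyl)-9-borabicyclo[3.3.1]nonane F2. This is joined with F1 by B-alkyl Suzuki–Miyaura coupling (PdCl2(dppf), aq K3PO4, THF, 50 °C) to give 1-(benzyloxy)-4-(6-bromohexyl)benzene F3.
   - Magnesium insertion (Mg, THF) gives {6-[4-(benzyloxy)phenyl]hexyl}magnesium bromide F4.
   - F4 adds 1,4 to 7 (CuBr·SMe2 10 mol %, TMSCl, THF, −78 °C) to give the silyl enol ether {[9-(4-(benzyloxy)phenyl)-1-(2,6-dimethoxyphenyl)non-1-en-1-yl]oxy}trimethylsilane F5.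
   - Dilute HCl converts F5 into 9-[4-(benzyloxy)phenyl]-1-(2,6-dimethoxyphenyl)nonan-1-one F6. Hydrogenolysis (H2, Pd/C, EtOAc, rt) then returns 8.

2. Step 3.
   - Risk: acylation of the phenolic oxygen, leading to oligoester formation, may compete during activation or on storage of the active ester.
   - Fallback: it sets out from 4 and comes back at 8. The protecting-group-free plan is given up for a temporary acetate.
   - Compound 4 is acetylated (Ac2O, pyridine, then aqueous work-up to hydrolyse any mixed anhydride) to 7-(4-acetoxyphenyl)heptanoic acid F7.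
   - Activation can now use the full acyl-transfer conditions (N-hydroxyphthalimide, DIC, DMAP cat., CH2Cl2) and gives 1,3-dioxoisoindolin-2-yl 7-(4-acetoxyphenyl)heptanoate F8.
   - Coupling of F8 with 7 under the conditions of step 5 gives 4-[9-(2,6-dimethoxyphenyl)-9-oxononyl]phenyl acetate F9. Methanolysis (K2CO3, MeOH, rt) then returns 8.

3. Step 4.
   - Risk: the vinyl ketone may polymerise on concentration, or the elimination may stall at the Mannich-base stage.
   - Fallback: it sets out from 6 and comes back at 7. A storable latent enone is used, so the free vinyl ketone is never isolated neat.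
   - A classical Mannich reaction of 6 (Me2NH·HCl, (CH2O)n, cat. HCl, EtOH, reflux, then basification) gives 3-(dimethylamino)-1-(2,6-dimethoxyphenyl)propan-1-one F10.
   - Quaternisation (MeI, Et2O, rt) gives crystalline 3-(2,6-dimethoxyphenyl)-N,N,N-trimethyl-3-oxopropan-1-aminium iodide F11.
   - Immediately before step 5, F11 is shaken with aq NaHCO3/CH2Cl2. The dried CH2Cl2 solution of 7 goes into the photoreaction without concentration.

**Further compounds**
F1 | step 5 | 1-(benzyloxy)-4-iodobenzene | Ic1ccc(OCc2ccccc2)cc1
F2 | step 5 | 9-(6-bromohexyl)-9-borabicyclo[3.3.1]nonane | BrCCCCCCB1C2CCCC1CCC2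
F3 | step 5 | 1-(benzyloxy)-4-(6-bromohexyl)benzene | BrCCCCCCc1ccc(OCc2ccccc2)cc1
F4 | step 5 | {6-[4-(benzyloxy)phenyl]hexyl}magnesium bromide | Br[Mg]CCCCCCc1ccc(OCc2ccccc2)cc1
F5 | step 5 | {[9-(4-(benzyloxy)phenyl)-1-(2,6-dimethoxyphenyl)non-1-en-1-yl]oxy}trimethylsilane | COc1cccc(OC)c1C(O[Si](C)(C)C)=CCCCCCCCc1ccc(OCc2ccccc2)cc1
F6 | step 5 | 9-[4-(benzyloxy)phenyl]-1-(2,6-dimethoxyphenyl)nonan-1-one | COc1cccc(OC)c1C(=O)CCCCCCCCc1ccc(OCc2ccccc2)cc1
F7 | step 3 | 7-(4-acetoxyphenyl)heptanoic acid | CC(=O)Oc1ccc(CCCCCCC(=O)O)cc1
F8 | step 3 | 1,3-dioxoisoindolin-2-yl 7-(4-acetoxyphenyl)heptanoate | CC(=O)Oc1ccc(CCCCCCC(=O)ON2C(=O)c3ccccc3C2=O)cc1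
F9 | step 3 | 4-[9-(2,6-dimethoxyphenyl)-9-oxononyl]phenyl acetate | COc1cccc(OC)c1C(=O)CCCCCCCCc1ccc(OC(C)=O)cc1
F10 | step 4 | 3-(dimethylamino)-1-(2,6-dimethoxyphenyl)propan-1-one | COc1cccc(OC)c1C(=O)CCN(C)C
F11 | step 4 | 3-(2,6-dimethoxyphenyl)-N,N,N-trimethyl-3-oxopropan-1-aminium iodide | COc1cccc(OC)c1C(=O)CC[N+](C)(C)C.[I-]
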